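**Strategy**

1. Cuts: the diaryl ether bond between the ring A oxygen and C1 of ring B is broken first, with two of the three free hydroxyls carried as methyl ethers. This opens the 22-membered ring to a twofold-symmetric open-chain diphenol. The two aryl–chain bonds (as aryl–alkyne bonds) and the two C–C bonds joining a C12 unit to two acetylene units are cut next.
2. Enabling feature: in ring B the ether carbon C1 is para to the C4 hydroxyl and sits between the C2 hydroxyl and the chain carbon C6, which is position 4 of a 5-alkylresorcinol. Ring A is the same 5-alkylresorcinol arylated on one oxygen, so both ends of the C16 chain carry the same ring and the ether bond is a para C–O phenol coupling between them.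
3. Forward order: a C12 dibromide and two acetylides give the C16 diyne, and two purchased dimethoxyphenyl rings are attached by a twofold Sonogashira coupling. Hydrogenation and removal of one methyl ether per ring follow; the macrocycle, the only ring made, is then closed by oxidative C–O coupling and the last two methyl ethers are cleaved.
4. Stereochemistry: the target has no stereocenter and no configured double bond; the sp3 carbon of the transient dienone is lost on rearomatization.

Key step: step 5

Remark on the chemistry: attack of the donor oxygen at either chain-flanked carbon of the acceptor ring (para or ortho to its free hydroxyl) leads to the same target after the final demethylation, because these two positions of a 5-alkylresorcinol are equivalent once both oxygens are free. The para-coupled isomer is the one carried through the steps.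

**Route**

Step 1
Reactants: 1 1,12-dibromododecane; 2 lithium acetylide ethylenediamine complex
Product: 3 hexadeca-1,15-diyne
Conditions: 2 (3 equiv), DMSO, 15 °C to rt
Reagents that add atoms: none
Why: Twofold SN2 alkylation of a terminal acetylide: the primary bromides of 1 are displaced by lithium acetylide, which DMSO and the diamine keep soluble and reactive, and substitution is favoured over elimination at unhindered primary carbons.

Step 2
Reactants: 3 hexadeca-1,15-diyne; 4 1-iodo-3,5-dimethoxybenzene
Product: 5 1,16-bis(3,5-dimethoxyphenyl)hexadeca-1,15-diyne
Conditions: 4 (2.2 equiv), Pd(PPh3)2Cl2 (cat.), CuI (cat.), Et3N, THF, degassed, rt to 45 °C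
Reagents that add atoms: none
Why: Twofold Sonogashira coupling: the aryl iodide adds oxidatively to zerovalent palladium already at room temperature and each terminal alkyne is delivered as its copper acetylide, with strict exclusion of O2 to hold back oxidative alkyne homocoupling.

Step 3
Reactants: 5 1,16-bis(3,5-dimethoxyphenyl)hexadeca-1,15-diyne
Product: 6 1,16-bis(3,5-dimethoxyphenyl)hexadecane
Conditions: H2 (1 atm), Pd/C, EtOAc/EtOH, rt
Reagents that add atoms: none
Why: Heterogeneous catalytic hydrogenation reduces both aryl alkynes fully to CH2–CH2, while the arenes and aryl methyl ethers are untouched at 1 atm H2 and room temperature.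

Step 4
Reactants: 6 1,16-bis(3,5-dimethoxyphenyl)hexadecane
Product: 7 5,5'-(hexadecane-1,16-diyl)bis(3-methoxyphenol)
Conditions: NaSEt (excess), DMF, 140 °C; then aq. HCl
Reagents that add atoms: none
Why: Nucleophilic O-demethylation (SN2 attack of ethanethiolate on the methyl carbon) that stops after one cleavage per ring because the aryloxide formed makes the remaining methoxy oxygen a far poorer leaving group, as is known for 5-alkylresorcinol dimethyl ethers.

Step 5
Reactants: 7 5,5'-(hexadecane-1,16-diyl)bis(3-methoxyphenol)
Product: 9 di-O-methyl grevirobstol B (22-membered diaryl ether; ring A methoxy; ring B methoxy ortho and free hydroxyl para to the ether carbon), via macrocyclic 4-aryloxycyclohexa-2,5-dienone 8 (not isolated)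
Conditions: CuCl2 (10 mol%), 1,4,7-triisopropyl-1,4,7-triazacyclononane (10 mol%), 2,6-diphenylpyridine, O2 (1 atm), toluene, 40 °C, about 1 mM, stopped at partial conversion, unreacted 7 recycled
Reagents that add atoms: none
Why: Proposed new method: the divalent copper–triazacyclononane complex binds each phenoxide and oxidizes it by one electron to a copper-bound phenoxyl radical; the phenoxyl oxygen of one ring then bonds to the para carbon of the other (the carbon between its methoxy group and the chain), giving the 4-aryloxycyclohexa-2,5-dienone 8, which enolizes to 9 while O2 returns monovalent copper to divalent copper. The closest known reaction type is the copper–amine aerobic para C–O coupling of phenols (poly(phenylene ether) formation and its regiocontrolled version with triazacyclononane complexes of divalent copper), together with macrocyclic diaryl ether closure by phenol oxidation with Tl(NO3)3; an intramolecular closure between two 3-alkoxy-5-alkylphenols has not been shown. The 22-membered ring is closed end to end by this single C–O bond between the two termini of an open twofold-symmetric chain, a strain-free macrocyclization whose entropic cost is met by high dilution. No stereocenter results, because the one sp3 carbon of 8 becomes aromatic again on tautomerization. The step needs C–O rather than C–C coupling and attack at a chain-flanked carbon rather than the carbon between the two oxygens: the bulky triisopropyl ligand around the copper-bound phenoxyl shields its ortho carbons and holds back free-radical C–C dimerization, each ring has only one free hydroxyl, and attack at the other chain-flanked (ortho) carbon would still converge on the target after step 6. Because 9 is a more easily oxidized 4-aryloxyphenol than 7, the reaction is interrupted early and unreacted 7 is returned to the step.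

Step 6
Reactants: 9 di-O-methyl grevirobstol B
Product: 10 grevirobstol B
Conditions: BBr3 (excess), CH2Cl2, −78 °C to rt; then H2O
Reagents that add atoms: none
Why: Lewis acid O-demethylation in which BBr3 complexes each methoxy oxygen and bromide removes the methyl group as MeBr, whereas the diaryl ether, which offers no alkyl carbon to bromide attack, and the saturated chain are left intact.

**Compound list**

1 | 1,12-dibromododecane | BrCCCCCCCCCCCCBr | starting material
2 | lithium acetylide ethylenediamine complex | [Li]C#C.NCCN | starting material
3 | hexadeca-1,15-diyne | C#CCCCCCCCCCCCCC#C | intermediate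
4 | 1-iodo-3,5-dimethoxybenzene | COc1cc(I)cc(OC)c1 | starting material
5 | 1,16-bis(3,5-dimethoxyphenyl)hexadeca-1,15-diyne | COc1cc(OC)cc(c1)C#CCCCCCCCCCCCCC#Cc1cc(OC)cc(OC)c1 | intermediate
6 | 1,16-bis(3,5-dimethoxyphenyl)hexadecane | COc1cc(OC)cc(c1)CCCCCCCCCCCCCCCCc1cc(OC)cc(OC)c1 | intermediate
7 | 5,5'-(hexadecane-1,16-diyl)bis(3-methoxyphenol) | COc1cc(O)cc(c1)CCCCCCCCCCCCCCCCc1cc(O)cc(OC)c1 | intermediate
8 | macrocyclic 4-aryloxycyclohexa-2,5-dienone (racemic at its sp3 carbon; formed in the flask, not isolated) | COc1cc2cc(c1)OC1C(OC)=CC(=O)C=C1CCCCCCCCCCCCCCCC2 | intermediate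
9 | di-O-methyl grevirobstol B | COc1cc2cc(c1)Oc1c(OC)cc(O)cc1CCCCCCCCCCCCCCCC2 | intermediate
10 | grevirobstol B | Oc1cc2cc(c1)Oc1c(O)cc(O)cc1CCCCCCCCCCCCCCCC2 | target

**Step count**

Total steps: 6. Longest linear sequence: 6 steps (1 → 3 → 5 → 6 → 7 → 9 → 10).

**Steps most likely to fail**

1. Step 5 (proposed new method). What may go wrong: C–C instead of C–O coupling, attack at the carbon between the two oxygens, intermolecular oligomerization, and further oxidation of the electron-rich aryloxyphenol product.

Fallback (known chemistry, sets out from 6 and rejoins at 10): the ether bond would be made by an intramolecular Ullmann coupling of a desymmetrized chain. One methyl ether of 6 would be cleaved with one equivalent of NaSEt in hot DMF, with unreacted 6 recycled, to give 3-[16-(3,5-dimethoxyphenyl)hexadecyl]-5-methoxyphenol F1. Acetylation (Ac2O, pyridine) would give 3-[16-(3,5-dimethoxyphenyl)hexadecyl]-5-methoxyphenyl acetate F2, in which the phenol ring is deactivated. N-Iodosuccinimide in MeCN should then iodinate the more electron-rich dimethoxy ring at the carbon between the chain and a methoxy group, giving 3-[16-(2-iodo-3,5-dimethoxyphenyl)hexadecyl]-5-methoxyphenyl acetate F3. K2CO3 in MeOH would free the phenol to give 3-[16-(2-iodo-3,5-dimethoxyphenyl)hexadecyl]-5-methoxyphenol F4. Ullmann macrocyclization (CuI, N,N-dimethylglycine, Cs2CO3, dioxane, 100 °C, high dilution) would close the 22-membered ring to tri-O-methyl grevirobstol B F5. BBr3 in CH2Cl2 would cleave all three methyl ethers and deliver 10.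

2. Step 4. What may go wrong: too little or too much ether cleavage across the two rings of a lipophilic long-chain substrate, giving mixtures of phenols that are hard to separate.

Fallback (sets out from 4, uses 3, rejoins at 7): the two oxygens would be told apart on the small aryl iodide before the chain is attached. Iodide 4 would be mono-demethylated with NaSEt in DMF, the phenol being separated from neutral material by base extraction, to give 3-iodo-5-methoxyphenol F6. Benzylation (BnBr, K2CO3, acetone) would give 1-(benzyloxy)-3-iodo-5-methoxybenzene F7. Twofold Sonogashira coupling of F7 with diyne 3 (Pd(PPh3)2Cl2, CuI, Et3N) would give 1,16-bis[3-(benzyloxy)-5-methoxyphenyl]hexadeca-1,15-diyne F8. Hydrogenation over Pd/C would saturate both alkynes and remove both benzyl groups in one operation, giving 7 directly.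

3. Step 2. What may go wrong: copper-mediated oxidative homocoupling of the terminal diyne to oligomers, and stalling after the first arylation.

Fallback (sets out from 3, uses 4, rejoins at 6): the aryl–chain bonds would be made by Suzuki–Miyaura coupling without copper acetylides. Twofold hydroboration of 3 with pinacolborane, catalysed by Cp2Zr(H)Cl, would give 2,2'-[(1E,15E)-hexadeca-1,15-diene-1,16-diyl]bis(4,4,5,5-tetramethyl-1,3,2-dioxaborolane) F9. Coupling with two equivalents of 4 (Pd(PPh3)4, aqueous K2CO3, dioxane, 80 °C) would give (1E,15E)-1,16-bis(3,5-dimethoxyphenyl)hexadeca-1,15-diene F10. Hydrogenation under the conditions of step 3 would give 6.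

**Further compounds**

F1 | step 5 | 3-[16-(3,5-dimethoxyphenyl)hexadecyl]-5-methoxyphenol | COc1cc(O)cc(c1)CCCCCCCCCCCCCCCCc1cc(OC)cc(OC)c1
F2 | step 5 | 3-[16-(3,5-dimethoxyphenyl)hexadecyl]-5-methoxyphenyl acetate | COc1cc(OC(C)=O)cc(c1)CCCCCCCCCCCCCCCCc1cc(OC)cc(OC)c1
F3 | step 5 | 3-[16-(2-iodo-3,5-dimethoxyphenyl)hexadecyl]-5-methoxyphenyl acetate | COc1cc(OC(C)=O)cc(c1)CCCCCCCCCCCCCCCCc1cc(OC)cc(OC)c1I
F4 | step 5 | 3-[16-(2-iodo-3,5-dimethoxyphenyl)hexadecyl]-5-methoxyphenol | COc1cc(O)cc(c1)CCCCCCCCCCCCCCCCc1cc(OC)cc(OC)c1I
F5 | step 5 | tri-O-methyl grevirobstol B | COc1cc2cc(c1)Oc1c(OC)cc(OC)cc1CCCCCCCCCCCCCCCC2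
F6 | step 4 | 3-iodo-5-methoxyphenol | COc1cc(O)cc(I)c1
F7 | step 4 | 1-(benzyloxy)-3-iodo-5-methoxybenzene | COc1cc(I)cc(OCc2ccccc2)c1
F8 | step 4 | 1,16-bis[3-(benzyloxy)-5-methoxyphenyl]hexadeca-1,15-diyne | COc1cc(OCc2ccccc2)cc(c1)C#CCCCCCCCCCCCCC#Cc1cc(OC)cc(OCc2ccccc2)c1
F9 | step 2 | 2,2'-[(1E,15E)-hexadeca-1,15-diene-1,16-diyl]bis(4,4,5,5-tetramethyl-1,3,2-dioxaborolane) | CC1(C)OB(OC1(C)C)/C=C/CCCCCCCCCCCC/C=C/B1OC(C)(C)C(C)(C)O1
F10 | step 2 | (1E,15E)-1,16-bis(3,5-dimethoxyphenyl)hexadeca-1,15-diene | COc1cc(OC)cc(c1)/C=C/CCCCCCCCCCCC/C=C/c1cc(OC)cc(OC)c1
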